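Count the ligand.

| flask | starting complex | incoming ligand | remark | time |
|---|---|---|---|---|
| maple | 0.24 M | 0.21 M | run made earlier |  |
| birch | 0.24 M | 0.46 M | run made earlier |  |
| cedar | 0.24 M | 1 M | run made earlier |  |
| north-west | 0.24 M | 0.192 M |  | 20 min |
| south | 0.24 M | 0.960 M |  | 20 min |
| north | 0.24 M | 0.360 M |  | 20 min |

- maple (time / min: complex with four exchanged / %, complex with three exchanged / %, starting complex / %): 1.50: 0.3, 2.0, 44.0; 4.00: 0.2, 1.7, 17.8; 8.00: 0, 2.8, 4.2; 20.0: 1.1, 6.4, 0.6
- birch (time / min: complex with four exchanged / %, complex with three exchanged / %, starting complex / %): 2.50: 2.7, 7.5, 4.5; 8.00: 8.7, 15.9, 0.2; 12.0: 12.8, 16.0, 1.4; 20.0: 18.6, 15.7, 0.3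
- cedar (time / min: complex with four exchanged / %, complex with three exchanged / %, starting complex / %): 5.00: 32.1, 19.8, 0.7; 10.0: 53.5, 9.3, 3.0; 15.0: 62.6, 5.2, 0.8; 20.0: 66.4, 2.6, 0

(standard deviation of a reading: 1 percentage point)

1. which of these holds the largest part of the starting complex at the end of north-west (complex with one exchanged / complex with three exchanged / complex with four exchanged / complex with two exchanged / starting complex)
2. which of these holds the largest part of the starting complex at the end of south (complex with one exchanged / complex with three exchanged / complex with four exchanged / complex with two exchanged / starting complex)
3. which of these holds the largest part of the starting complex at the end of north (complex with one exchanged / complex with three exchanged / complex with four exchanged / complex with two exchanged / starting complex)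
4. amount of complex with four exchanged at the end of north, in percent of the starting complex charged

- the analysis behind the earlier runs scatters by 1 percentage point, standard deviation

Does every charged complex stay on the exchange ladder? In cedar at 20.0 min, complex with four exchanged and complex with three exchanged read 69.0 % together, and complex with three exchanged is fading. I freeze that reading as the ladder share, the part of the charge that goes on taking up incoming ligand.

How much ligand does each of those complexes then get? The ligand per kept complex, the charged [incoming ligand] over [starting complex] times the ladder share, is a mean number of exchanges. For north it is 2.17, which lands nearest complex with two exchanged, so I put that species first there. For south it is 5.80, more than the 4 places on the complex, so complex with four exchanged leads. For north-west it is 1.16, between complex with one exchanged and complex with two exchanged, and I leave that open. This reckoning names a leader and gives no amount.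

The forecast names complex with one exchanged for north-west, complex with four exchanged for south and complex with one exchanged for north, with 8 % of complex with four exchanged in north. For north it differs from my reckoning, with “leaving a mean near one for the rest”.

The flask gives complex with two exchanged in north-west, complex with four exchanged in south and complex with two exchanged in north, with 9.66 % of complex with four exchanged in north.

    starting complex + incoming ligand → leaving ligand + complex with one exchanged (k = 0.0546 /M/s)
    complex with one exchanged + incoming ligand → leaving ligand + complex with two exchanged (k = 0.127 /M/s)
    complex with two exchanged + incoming ligand → leaving ligand + complex with three exchanged (k = 0.0188 /M/s)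
    complex with three exchanged + incoming ligand → leaving ligand + complex with four exchanged (k = 0.0265 /M/s)
    leaving ligand + starting complex → side product (k = 0.0978 /M/s)
    incoming ligand ⇌ dormant form (K = 1.18, k = 0.0173 /s)

In north at 0.334 min, starting complex passes to complex with one exchanged 1.7 times as fast as to side product at that moment, and side product ends at 49.7 %. The ladder share in north is therefore 50.3 %, less than cedar's reading, and the ligand per kept complex is 2.98, more than 2.17. In north-west, side product at 59.7 % gives 1.98, and complex with two exchanged stands at 26.9 %.

The readings were computed for an exercise; noise was put on by code.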